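**Strategy.** Six contiguous atoms of the target, namely the hydroxymethyl carbon, the sp2 carbon that carries it, the neighbouring vinylic CH, the allylic methylene, the carbinol carbon and the carbinol oxygen, are treated as the ring of a 3-alkyl-5,6-dihydropyran-2-one that is reduced later. Inside that six-membered lactone the hydroxymethyl carbon and the carbinol arm can only be cis. A ruthenium-catalysed ring-closing metathesis makes this trisubstituted alkene and the lactone ring in a single operation. Its substrate is the 2-methylidene ester formed from (R)-1-(furan-3-yl)but-3-en-1-ol and an (E)-configured acid carrying the trimethylcyclohexenyl chain; the furan serves as a latent butenolide.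

Key step: step 9

Assumption: the (R)-configured phosphoric acid catalyst is taken to deliver the allyl group to the Re face of 3-furaldehyde, as it does with other aromatic aldehydes, which gives the (R)-alcohol; hydroxybutenolide 20 is expected as a mixture of epimers at its lactol carbon, a centre that step 12 removes.

**Route**

Step 1
Reactants: 1 3-furaldehyde; 2 allylboronic acid pinacol ester
Product: 4 (R)-1-(furan-3-yl)but-3-en-1-ol, via pinacol borate ester 3 (not isolated)
Conditions: (R)-TRIP phosphoric acid (5 mol %), toluene, −30 °C; aqueous work-up, SiO2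
Reagents that add atoms: none
Why: Chiral phosphoric acid-catalysed allylboration runs through a closed chair-like six-membered transition state in which the catalyst activates a boronate oxygen and binds the formyl group, so the (R)-catalyst should expose the Re face and set the (R)-carbinol, the borate 3 being hydrolysed on work-up.

Step 2
Reactants: 5 dihydro-β-ionone
Product: 7 2-(but-3-yn-1-yl)-1,3,3-trimethylcyclohex-1-ene, via enol diethyl phosphate 6 (not isolated)
Conditions: LDA (1.05 equiv), THF, −78 °C; ClP(O)(OEt)2, −78 °C to rt; LDA (2.3 equiv), THF, −78 °C to rt; aq. NH4Cl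
Reagents that add atoms: none
Why: Methyl ketone to terminal alkyne conversion by kinetic deprotonation at the methyl group, O-phosphorylation and base-induced β-elimination of diethyl phosphate from the terminal enol phosphate, which gives the lithium acetylide that is protonated on work-up.

Step 3
Reactants: 7 2-(but-3-yn-1-yl)-1,3,3-trimethylcyclohex-1-ene
Product: 10 (E)-4-methyl-6-(2,6,6-trimethylcyclohex-1-en-1-yl)hex-3-en-1-ol, via alkenyldimethylalane 8 (not isolated), via lithium alkenylaluminate 9 (not isolated)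
Conditions: Me3Al (2 equiv), Cp2ZrCl2 (0.25 equiv), CH2Cl2, rt; volatiles removed; n-BuLi (1 equiv), THF/hexane, −78 to 0 °C; ethylene oxide (THF solution, 3 equiv), 0 °C to rt; aq. Rochelle salt
Reagents that add atoms: trimethylaluminium C[Al](C)C; ethylene oxide C1CO1
Why: Zirconium-catalysed Negishi carboalumination adds methyl and aluminium syn across the terminal alkyne with aluminium at the terminus, which fixes the (E)-trisubstituted alkene, and the derived ate complex transfers its alkenyl group to ethylene oxide with retention of geometry.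

Step 4
Reactants: 10 (E)-4-methyl-6-(2,6,6-trimethylcyclohex-1-en-1-yl)hex-3-en-1-ol
Product: 11 2-[(E)-6-bromo-3-methylhex-3-en-1-yl]-1,3,3-trimethylcyclohex-1-ene
Conditions: CBr4, PPh3, CH2Cl2, 0 °C
Reagents that add atoms: carbon tetrabromide BrC(Br)(Br)Br
Why: Appel reaction, in which the primary alcohol is activated as an alkoxyphosphonium ion and displaced by bromide under neutral conditions that leave both alkenes untouched.

Step 5
Reactants: 11 2-[(E)-6-bromo-3-methylhex-3-en-1-yl]-1,3,3-trimethylcyclohex-1-ene; 12 triethyl phosphonoacetate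
Product: 13 ethyl (5E)-2-(diethoxyphosphoryl)-6-methyl-8-(2,6,6-trimethylcyclohex-1-en-1-yl)oct-5-enoate
Conditions: 12 (2 equiv), NaH (1.8 equiv), DME, 0 °C to rt; then 11, NaI (cat.), 80 °C
Reagents that add atoms: none
Why: SN2 C-alkylation of the sodium phosphonoacetate by the primary bromide, with excess nucleophile to limit dialkylation; the new centre at C2 is formed racemic and is destroyed in step 6.

Step 6
Reactants: 13 ethyl (5E)-2-(diethoxyphosphoryl)-6-methyl-8-(2,6,6-trimethylcyclohex-1-en-1-yl)oct-5-enoate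
Product: 14 ethyl (5E)-6-methyl-2-methylidene-8-(2,6,6-trimethylcyclohex-1-en-1-yl)oct-5-enoate
Conditions: 37 % aq. HCHO, K2CO3, THF/H2O, 70 °C
Reagents that add atoms: formaldehyde C=O
Why: Horner–Wadsworth–Emmons olefination of the α-alkyl phosphonoacetate with formaldehyde, the standard entry to α-substituted acrylates, which raises no geometry question because the new alkene is a methylidene.

Step 7
Reactants: 14 ethyl (5E)-6-methyl-2-methylidene-8-(2,6,6-trimethylcyclohex-1-en-1-yl)oct-5-enoate
Product: 15 (5E)-6-methyl-2-methylidene-8-(2,6,6-trimethylcyclohex-1-en-1-yl)oct-5-enoic acid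
Conditions: LiOH·H2O, THF/MeOH/H2O, rt; then 1 M HCl
Reagents that add atoms: lithium hydroxide [Li+].[OH-]
Why: Saponification by acyl–oxygen cleavage, which an α-alkyl acrylate tolerates because conjugate addition to the hindered methylidene is slow.

Step 8
Reactants: 15 (5E)-6-methyl-2-methylidene-8-(2,6,6-trimethylcyclohex-1-en-1-yl)oct-5-enoic acid; 4 (R)-1-(furan-3-yl)but-3-en-1-ol
Product: 16 (1R)-1-(furan-3-yl)but-3-en-1-yl (5E)-6-methyl-2-methylidene-8-(2,6,6-trimethylcyclohex-1-en-1-yl)oct-5-enoate
Conditions: DCC, DMAP (0.3 equiv), CH2Cl2, 0 °C to rt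
Reagents that add atoms: none
Why: Steglich esterification acylates the alcohol oxygen without touching the C–O bond of the carbinol, so the (R) configuration is retained.

Step 9
Reactants: 16 (1R)-1-(furan-3-yl)but-3-en-1-yl (5E)-6-methyl-2-methylidene-8-(2,6,6-trimethylcyclohex-1-en-1-yl)oct-5-enoate
Product: 17 (6R)-6-(furan-3-yl)-3-[(3E)-4-methyl-6-(2,6,6-trimethylcyclohex-1-en-1-yl)hex-3-en-1-yl]-5,6-dihydro-2H-pyran-2-one
Conditions: Grubbs II (5 mol %), 1,4-benzoquinone (10 mol %), toluene (0.005 M), 80 °C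
Reagents that add atoms: none
Why: Olefin metathesis by the Chauvin mechanism: the ruthenium benzylidene initiates at the monosubstituted vinyl group, the new alkylidene adds intramolecularly across the 1,1-disubstituted acrylate C=CH2 in a [2+2] cycloaddition, and cycloreversion of the ruthenacyclobutane releases the lactone and Ru=CH2, with net loss of ethylene. The closest known reaction type is the ring-closing metathesis of α-alkyl acrylates of homoallylic alcohols to 3-alkyl-5,6-dihydropyran-2-ones with second-generation NHC–ruthenium catalysts. The ring is closed by forming the C3=C4 bond of a six-membered lactone with the new double bond endocyclic, so only the cis alkene, with the ester carbonyl and the C5 methylene on the same side, can form. No stereocentre is created and C6 is not a reacting atom, so the (R) configuration set in step 1 is carried through unchanged. The selectivity needed is among four C=C bonds and the furan: the trisubstituted chain alkene and the tetrasubstituted ring alkene are too hindered to enter the cycle, closure onto the chain alkene would in any case need a nine-membered ring, and the furan is aromatic. High dilution disfavours dimerisation through the vinyl groups and benzoquinone suppresses hydride-mediated migration of the terminal alkene.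

Step 10
Reactants: 17 (6R)-6-(furan-3-yl)-3-[(3E)-4-methyl-6-(2,6,6-trimethylcyclohex-1-en-1-yl)hex-3-en-1-yl]-5,6-dihydro-2H-pyran-2-one
Product: 18 (2Z,5R)-5-(furan-3-yl)-2-[(3E)-4-methyl-6-(2,6,6-trimethylcyclohex-1-en-1-yl)hex-3-en-1-yl]pent-2-ene-1,5-diol
Conditions: DIBAL-H (4.5 equiv), CH2Cl2, −78 °C to rt; aq. Rochelle salt
Reagents that add atoms: none
Why: DIBAL-H 1,2-reduction of the unsaturated lactone gives the lactol aluminate, which opens on warming and is reduced again to the primary allylic alcohol, leaving the ring-derived (Z) geometry and the carbinol centre unchanged.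

Step 11
Reactants: 18 (2Z,5R)-5-(furan-3-yl)-2-[(3E)-4-methyl-6-(2,6,6-trimethylcyclohex-1-en-1-yl)hex-3-en-1-yl]pent-2-ene-1,5-diol
Product: 20 5-hydroxy-4-[(1R,3Z,7E)-1-hydroxy-4-(hydroxymethyl)-8-methyl-10-(2,6,6-trimethylcyclohex-1-en-1-yl)deca-3,7-dien-1-yl]furan-2(5H)-one, via furan endoperoxide 19 (not isolated)
Conditions: O2, hν (visible), TPP (cat.), i-Pr2NEt (10 equiv), CH2Cl2, −78 °C, stopped at full consumption of 18; then warm to rt
Reagents that add atoms: dioxygen O=O
Why: Dye-sensitised photooxygenation, in which [4+2] addition of singlet oxygen to the furan should outrun ene reactions of the hindered alkenes at −78 °C and the hindered amine removes the bridgehead hydrogen remote from the side chain (Kornblum–DeLaMare-type fragmentation), placing the carbonyl there and the lactol carbon next to the substituent; the lactol centre is uncontrolled and is removed in step 12.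

Step 12
Reactants: 20 5-hydroxy-4-[(1R,3Z,7E)-1-hydroxy-4-(hydroxymethyl)-8-methyl-10-(2,6,6-trimethylcyclohex-1-en-1-yl)deca-3,7-dien-1-yl]furan-2(5H)-one
Product: 21 4-[(1R,3Z,7E)-1-hydroxy-4-(hydroxymethyl)-8-methyl-10-(2,6,6-trimethylcyclohex-1-en-1-yl)deca-3,7-dien-1-yl]furan-2(5H)-one
Conditions: NaBH4, EtOH/THF, 0 °C; then 1 M HCl to pH 3
Reagents that add atoms: none
Why: Borohydride reduction of the ring-opened aldehyde tautomer of the γ-hydroxybutenolide gives a (Z)-4-hydroxy-2-enoate that relactonises on acidification to the β-substituted butenolide, with the carbinol centre not involved.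

**Compound list**

1 | 3-furaldehyde (furan-3-carbaldehyde) | O=Cc1ccoc1 | starting material
2 | allylboronic acid pinacol ester | C=CCB1OC(C)(C)C(C)(C)O1 | starting material
3 | 2-{[(1R)-1-(furan-3-yl)but-3-en-1-yl]oxy}-4,4,5,5-tetramethyl-1,3,2-dioxaborolane | C=CC[C@@H](OB1OC(C)(C)C(C)(C)O1)c1ccoc1 | intermediate
4 | (R)-1-(furan-3-yl)but-3-en-1-ol | C=CC[C@@H](O)c1ccoc1 | intermediate
5 | dihydro-β-ionone | CC(=O)CCC1=C(C)CCCC1(C)C | starting material
6 | diethyl 4-(2,6,6-trimethylcyclohex-1-en-1-yl)but-1-en-2-yl phosphate | C=C(CCC1=C(C)CCCC1(C)C)OP(=O)(OCC)OCC | intermediate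
7 | 2-(but-3-yn-1-yl)-1,3,3-trimethylcyclohex-1-ene | C#CCCC1=C(C)CCCC1(C)C | intermediate
8 | dimethyl[(E)-2-methyl-4-(2,6,6-trimethylcyclohex-1-en-1-yl)but-1-en-1-yl]alane | C[Al](C)/C=C(\C)CCC1=C(C)CCCC1(C)C | intermediate
9 | lithium butyldimethyl[(E)-2-methyl-4-(2,6,6-trimethylcyclohex-1-en-1-yl)but-1-en-1-yl]aluminate | [Li+].CCCC[Al-](C)(C)/C=C(\C)CCC1=C(C)CCCC1(C)C | intermediate
10 | (E)-4-methyl-6-(2,6,6-trimethylcyclohex-1-en-1-yl)hex-3-en-1-ol | OCC/C=C(\C)CCC1=C(C)CCCC1(C)C | intermediate
11 | 2-[(E)-6-bromo-3-methylhex-3-en-1-yl]-1,3,3-trimethylcyclohex-1-ene | BrCC/C=C(\C)CCC1=C(C)CCCC1(C)C | intermediate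
12 | triethyl phosphonoacetate | CCOC(=O)CP(=O)(OCC)OCC | starting material
13 | ethyl (5E)-2-(diethoxyphosphoryl)-6-methyl-8-(2,6,6-trimethylcyclohex-1-en-1-yl)oct-5-enoate (racemic at C2) | CCOC(=O)C(CC/C=C(\C)CCC1=C(C)CCCC1(C)C)P(=O)(OCC)OCC | intermediate
14 | ethyl (5E)-6-methyl-2-methylidene-8-(2,6,6-trimethylcyclohex-1-en-1-yl)oct-5-enoate | C=C(CC/C=C(\C)CCC1=C(C)CCCC1(C)C)C(=O)OCC | intermediate
15 | (5E)-6-methyl-2-methylidene-8-(2,6,6-trimethylcyclohex-1-en-1-yl)oct-5-enoic acid | C=C(CC/C=C(\C)CCC1=C(C)CCCC1(C)C)C(=O)O | intermediate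
16 | (1R)-1-(furan-3-yl)but-3-en-1-yl (5E)-6-methyl-2-methylidene-8-(2,6,6-trimethylcyclohex-1-en-1-yl)oct-5-enoate | C=C(CC/C=C(\C)CCC1=C(C)CCCC1(C)C)C(=O)O[C@H](CC=C)c1ccoc1 | intermediate
17 | (6R)-6-(furan-3-yl)-3-[(3E)-4-methyl-6-(2,6,6-trimethylcyclohex-1-en-1-yl)hex-3-en-1-yl]-5,6-dihydro-2H-pyran-2-one | O=C1O[C@@H](c2ccoc2)CC=C1CC/C=C(\C)CCC3=C(C)CCCC3(C)C | intermediate
18 | (2Z,5R)-5-(furan-3-yl)-2-[(3E)-4-methyl-6-(2,6,6-trimethylcyclohex-1-en-1-yl)hex-3-en-1-yl]pent-2-ene-1,5-diol | CC1=C(CC/C(C)=C/CC/C(=C/C[C@@H](O)c2ccoc2)CO)C(C)(C)CCC1 | intermediate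
19 | (2Z,5R)-2-[(3E)-4-methyl-6-(2,6,6-trimethylcyclohex-1-en-1-yl)hex-3-en-1-yl]-5-(2,3,7-trioxabicyclo[2.2.1]hept-5-en-5-yl)pent-2-ene-1,5-diol (bridgehead configuration unassigned) | CC1=C(CC/C(C)=C/CC/C(=C/C[C@@H](O)C2=CC3OOC2O3)CO)C(C)(C)CCC1 | intermediate
20 | 5-hydroxy-4-[(1R,3Z,7E)-1-hydroxy-4-(hydroxymethyl)-8-methyl-10-(2,6,6-trimethylcyclohex-1-en-1-yl)deca-3,7-dien-1-yl]furan-2(5H)-one (epimers at C5 of the furanone) | CC1=C(CC/C(C)=C/CC/C(=C/C[C@@H](O)C2=CC(=O)OC2O)CO)C(C)(C)CCC1 | intermediate
21 | 4-[(1R,3Z,7E)-1-hydroxy-4-(hydroxymethyl)-8-methyl-10-(2,6,6-trimethylcyclohex-1-en-1-yl)deca-3,7-dien-1-yl]furan-2(5H)-one | CC1=C(CC/C(C)=C/CC/C(=C/C[C@@H](O)C2=CC(=O)OC2)CO)C(C)(C)CCC1 | target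

**Step count**

Total steps: 12. Longest linear sequence: 11 steps (steps 2 to 12, from dihydro-β-ionone); step 1 is the only step of the second branch.

**Steps most likely to fail**

Step 9. After initiation at the vinyl group, the alkylidene may not engage the electron-poor 1,1-disubstituted acrylate alkene fast enough, so that dimerisation through the vinyl groups or double-bond migration takes over. The fallback makes the same C3=C4 bond by a Z-selective olefination and then closes the ring by lactonisation. It sets out from bromide 11 and alcohol 4 and comes back to the route at lactone 17. Alkylation of ethyl (diphenoxyphosphoryl)acetate with 11 (NaH, DME, NaI cat.) should give ethyl (5E)-2-(diphenoxyphosphoryl)-6-methyl-8-(2,6,6-trimethylcyclohex-1-en-1-yl)oct-5-enoate F1. Silylation of 4 (TBSCl, imidazole, DMF) should give tert-butyl{[(1R)-1-(furan-3-yl)but-3-en-1-yl]oxy}dimethylsilane F2. Johnson–Lemieux cleavage of its vinyl group (OsO4 cat., NaIO4, 2,6-lutidine, dioxane/H2O) should give (3R)-3-[(tert-butyldimethylsilyl)oxy]-3-(furan-3-yl)propanal F3. Horner–Wadsworth–Emmons olefination of F3 with F1 in its Z-selective diaryl phosphonate form (Ando variant; t-BuOK, THF, −78 °C) should give ethyl (2Z,5R)-5-[(tert-butyldimethylsilyl)oxy]-5-(furan-3-yl)-2-[(3E)-4-methyl-6-(2,6,6-trimethylcyclohex-1-en-1-yl)hex-3-en-1-yl]pent-2-enoate F4. HF·pyridine in THF removes the silyl group, and the (Z)-δ-hydroxy ester should close to 17, with PPTS in warm toluene if closure is slow.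

Step 11. Singlet oxygen may be diverted into ene reactions at the tetrasubstituted ring alkene and the trisubstituted alkenes, or the endoperoxide may fragment from the bridgehead next to the side chain and give the regioisomeric lactol. The fallback places a trimethylsilyl group at C5 of the furan, which speeds up oxygen capture and fixes the carbonyl position by silyl migration to the peroxide oxygen, without base. It sets out from 3-furaldehyde 1 and comes back to the route at hydroxybutenolide 20. Temporary protection of 1 as its lithium morpholide adduct, lithiation at C5 (s-BuLi, THF, −78 °C) and quenching with Me3SiCl should give 5-(trimethylsilyl)furan-3-carbaldehyde F5. This aldehyde is taken through steps 1, 8, 9 and 10 unchanged. These should give in turn (1R)-1-[5-(trimethylsilyl)furan-3-yl]but-3-en-1-ol F6, (1R)-1-[5-(trimethylsilyl)furan-3-yl]but-3-en-1-yl (5E)-6-methyl-2-methylidene-8-(2,6,6-trimethylcyclohex-1-en-1-yl)oct-5-enoate F7, (6R)-3-[(3E)-4-methyl-6-(2,6,6-trimethylcyclohex-1-en-1-yl)hex-3-en-1-yl]-6-[5-(trimethylsilyl)furan-3-yl]-5,6-dihydro-2H-pyran-2-one F8 and (2Z,5R)-2-[(3E)-4-methyl-6-(2,6,6-trimethylcyclohex-1-en-1-yl)hex-3-en-1-yl]-5-[5-(trimethylsilyl)furan-3-yl]pent-2-ene-1,5-diol F9. Photooxygenation of F9 (O2, hν, TPP, CH2Cl2, −78 °C, then water) should give 20.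

Step 3. Transfer of the alkenyl group from aluminium to ethylene oxide may be incomplete, or be accompanied by butyl transfer and protodemetalation. The fallback separates the carbometalation from the C–C bond formation. It sets out from alkyne 7 and comes back to the route at alcohol 10. The alkenylalane from the same carboalumination is quenched with iodine (THF, −30 °C) to give 2-[(3E)-4-iodo-3-methylbut-3-en-1-yl]-1,3,3-trimethylcyclohex-1-ene F10. Iodine–lithium exchange (t-BuLi, Et2O, −78 °C) and opening of ethylene oxide by the vinyllithium in the presence of BF3·OEt2 should give 10 with retention of the alkene geometry.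

**Further compounds**

F1 | step 9 | ethyl (5E)-2-(diphenoxyphosphoryl)-6-methyl-8-(2,6,6-trimethylcyclohex-1-en-1-yl)oct-5-enoate | CCOC(=O)C(CC/C=C(\C)CCC1=C(C)CCCC1(C)C)P(=O)(Oc1ccccc1)Oc1ccccc1
F2 | step 9 | tert-butyl{[(1R)-1-(furan-3-yl)but-3-en-1-yl]oxy}dimethylsilane | C=CC[C@@H](O[Si](C)(C)C(C)(C)C)c1ccoc1
F3 | step 9 | (3R)-3-[(tert-butyldimethylsilyl)oxy]-3-(furan-3-yl)propanal | O=CC[C@@H](O[Si](C)(C)C(C)(C)C)c1ccoc1
F4 | step 9 | ethyl (2Z,5R)-5-[(tert-butyldimethylsilyl)oxy]-5-(furan-3-yl)-2-[(3E)-4-methyl-6-(2,6,6-trimethylcyclohex-1-en-1-yl)hex-3-en-1-yl]pent-2-enoate | CCOC(=O)/C(CC/C=C(\C)CCC1=C(C)CCCC1(C)C)=C\C[C@@H](O[Si](C)(C)C(C)(C)C)c1ccoc1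
F5 | step 11 | 5-(trimethylsilyl)furan-3-carbaldehyde | O=Cc1coc([Si](C)(C)C)c1
F6 | step 11 | (1R)-1-[5-(trimethylsilyl)furan-3-yl]but-3-en-1-ol | C=CC[C@@H](O)c1coc([Si](C)(C)C)c1
F7 | step 11 | (1R)-1-[5-(trimethylsilyl)furan-3-yl]but-3-en-1-yl (5E)-6-methyl-2-methylidene-8-(2,6,6-trimethylcyclohex-1-en-1-yl)oct-5-enoate | C=C(CC/C=C(\C)CCC1=C(C)CCCC1(C)C)C(=O)O[C@H](CC=C)c1coc([Si](C)(C)C)c1
F8 | step 11 | (6R)-3-[(3E)-4-methyl-6-(2,6,6-trimethylcyclohex-1-en-1-yl)hex-3-en-1-yl]-6-[5-(trimethylsilyl)furan-3-yl]-5,6-dihydro-2H-pyran-2-one | O=C1O[C@@H](c2coc([Si](C)(C)C)c2)CC=C1CC/C=C(\C)CCC3=C(C)CCCC3(C)C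
F9 | step 11 | (2Z,5R)-2-[(3E)-4-methyl-6-(2,6,6-trimethylcyclohex-1-en-1-yl)hex-3-en-1-yl]-5-[5-(trimethylsilyl)furan-3-yl]pent-2-ene-1,5-diol | CC1=C(CC/C(C)=C/CC/C(=C/C[C@@H](O)c2coc([Si](C)(C)C)c2)CO)C(C)(C)CCC1
F10 | step 3 | 2-[(3E)-4-iodo-3-methylbut-3-en-1-yl]-1,3,3-trimethylcyclohex-1-ene | I/C=C(\C)CCC1=C(C)CCCC1(C)C
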